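**Plan**

- Retrosynthesis: first the C3–H and C4–H bonds are cut (retro syn-hydrogenation to a 2,5-dihydrofuran). Then the O1–C5 bond is cut and O1 is re-bonded to C3, which contracts the oxolane (O1, C2, C3, C4, C5) to a 2-aryl-3-vinyloxirane (O1, C2, C3) carrying C4=C5H2. Then the oxirane oxygen is removed (retro-Sharpless) to a 1,3-dienol. Last, the C3–C4 bond (Suzuki), the C2=C3 alkene (Wittig) and the ArCH2–C4 bond (Grignard allylation) are cut.
- Enabling feature: O1 lies between the benzylic C2–H and an unsubstituted C5H2, and C3–C4–C5 is a saturated allyl unit whose two CH hydrogens can be added last. The five-membered ring is therefore the 1,3-oxygen-shift (strain-release) isomer of a vinyl oxirane whose terminal =CH2 is C5.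
- Forward: two aryl fragments → bromoallyl alcohol + alkenyl boronate → dienol (all carbons in place) → oxirane (three-membered ring) → 2,5-dihydrofuran (five-membered ring) → oxolane.
- Stereochemistry: C2 is set by Sharpless epoxidation with L-(+)-DIPT, and its C–O bond is never broken afterwards. The second oxirane centre, the C3=C4 double bond and the silyl ether are temporary helpers. C3 and C4 are set together by syn-hydrogenation anti to the C2 aryl group, giving the all-cis (2R,3R,4R) oxolane.

Key step: step 8

Remark on the chemistry: the target SMILES is read as the all-cis (2R,3R,4R) oxolane, with 3,4,5-trimethoxyphenyl at C2, CH2OH at C3 and 2,4,5-trimethoxybenzyl at C4.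

**Route**

Step 1
Reactants: 1 1-bromo-2,4,5-trimethoxybenzene; 2 2,3-dibromoprop-1-ene
Product: 4 1-(2-bromoprop-2-en-1-yl)-2,4,5-trimethoxybenzene, via aryl Grignard reagent 3 (not isolated)
Conditions: Mg, I2 (cat.), THF, reflux; then 2, CuI (5 mol%), THF, 0 °C to rt
Reagents that add atoms: none
Why: Copper-catalysed allylic substitution of the aryl Grignard reagent on the allylic C–Br bond of 2 (SN2 and SN2′ give the same product) should be far faster than any reaction at the vinylic C–Br bond, which is kept as the handle for step 2.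

Step 2
Reactants: 4 1-(2-bromoprop-2-en-1-yl)-2,4,5-trimethoxybenzene
Product: 5 4,4,5,5-tetramethyl-2-[3-(2,4,5-trimethoxyphenyl)prop-1-en-2-yl]-1,3,2-dioxaborolane
Conditions: B2pin2, PdCl2(PPh3)2 (3 mol%), PPh3 (6 mol%), KOPh, toluene, 50 °C
Reagents that add atoms: bis(pinacolato)diboron, CC1(C)OB(OC1(C)C)B1OC(C)(C)C(C)(C)O1
Why: Miyaura borylation of a 1-alkenyl bromide under weak-base (phenoxide) conditions should replace Br by Bpin without Suzuki homocoupling or migration of the 1,1-disubstituted double bond.

Step 3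
Reactants: 6 ethyl (triphenylphosphoranylidene)acetate; 7 3,4,5-trimethoxybenzaldehyde
Product: 9 ethyl (Z)-2-bromo-3-(3,4,5-trimethoxyphenyl)prop-2-enoate, via bromo ylide 8 (not isolated)
Conditions: 6, NBS, CH2Cl2, −20 °C; then 7, −20 °C to rt
Reagents that add atoms: N-bromosuccinimide, O=C1CCC(=O)N1Br
Why: One-pot halogenation–Wittig olefination: NBS brominates the stabilised ylide, the succinimide anion deprotonates the phosphonium salt to the bromo ylide 8, and this stabilised ylide should olefinate the aldehyde with the aryl group trans to the ester, i.e. the (Z)-α-bromoacrylate.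

Step 4
Reactants: 9 ethyl (Z)-2-bromo-3-(3,4,5-trimethoxyphenyl)prop-2-enoate
Product: 10 (Z)-2-bromo-3-(3,4,5-trimethoxyphenyl)prop-2-en-1-ol
Conditions: DIBAL-H (2.2 equiv), CH2Cl2, −78 °C; Rochelle salt work-up
Reagents that add atoms: none
Why: 1,2-Reduction of the α,β-unsaturated ester by DIBAL-H at low temperature should give the allylic alcohol without touching the vinylic bromide or the alkene geometry.

Step 5
Reactants: 10 (Z)-2-bromo-3-(3,4,5-trimethoxyphenyl)prop-2-en-1-ol; 5 4,4,5,5-tetramethyl-2-[3-(2,4,5-trimethoxyphenyl)prop-1-en-2-yl]-1,3,2-dioxaborolane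
Product: 11 (E)-2-[3-(2,4,5-trimethoxyphenyl)prop-1-en-2-yl]-3-(3,4,5-trimethoxyphenyl)prop-2-en-1-ol
Conditions: Pd(dppf)Cl2 (5 mol%), K3PO4, THF/H2O, 60 °C
Reagents that add atoms: none
Why: Suzuki–Miyaura coupling of an alkenyl bromide with an alkenyl boronate proceeds with retention of the bromoalkene geometry and tolerates the free allylic alcohol, so it should give the 2,3-disubstituted 1,3-diene with the aryl group trans to CH2OH.

Step 6
Reactants: 11 (E)-2-[3-(2,4,5-trimethoxyphenyl)prop-1-en-2-yl]-3-(3,4,5-trimethoxyphenyl)prop-2-en-1-ol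
Product: 12 [(2S,3S)-2-[3-(2,4,5-trimethoxyphenyl)prop-1-en-2-yl]-3-(3,4,5-trimethoxyphenyl)oxiran-2-yl]methanol
Conditions: Ti(OiPr)4 (10 mol%), L-(+)-DIPT (14 mol%), TBHP (isooctane), 4 Å MS, CH2Cl2, −20 °C
Reagents that add atoms: tert-butyl hydroperoxide, CC(C)(C)OO
Why: Sharpless asymmetric epoxidation is hydroxyl-directed and so should select the allylic trisubstituted alkene over the homoallylic 1,1-disubstituted one; with L-(+)-DIPT oxygen is delivered to the face that gives the (2S,3S)-epoxy alcohol, as for (E)-2-substituted cinnamyl alcohols, which fixes the aryl-bearing carbon that becomes C2 of the target.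

Step 7
Reactants: 12 [(2S,3S)-2-[3-(2,4,5-trimethoxyphenyl)prop-1-en-2-yl]-3-(3,4,5-trimethoxyphenyl)oxiran-2-yl]methanol
Product: 13 tert-butyl(dimethyl){[(2S,3S)-2-[3-(2,4,5-trimethoxyphenyl)prop-1-en-2-yl]-3-(3,4,5-trimethoxyphenyl)oxiran-2-yl]methoxy}silane
Conditions: TBSCl, imidazole, DMF, 0 °C to rt
Reagents that add atoms: tert-butyldimethylsilyl chloride, CC(C)(C)[Si](C)(C)Cl
Why: Standard imidazole-mediated silylation masks the primary alcohol as a non-participating ether, so that it can neither open the oxirane nor bind copper in step 8.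

Step 8
Reactants: 13 tert-butyl(dimethyl){[(2S,3S)-2-[3-(2,4,5-trimethoxyphenyl)prop-1-en-2-yl]-3-(3,4,5-trimethoxyphenyl)oxiran-2-yl]methoxy}silane
Product: 14 tert-butyl(dimethyl){[(2S)-2-(3,4,5-trimethoxyphenyl)-4-[(2,4,5-trimethoxyphenyl)methyl]-2,5-dihydrofuran-3-yl]methoxy}silane
Conditions: Cu(hfacac)2 (5 mol%), toluene, 150 °C, sealed tube
Reagents that add atoms: none
Why: The copper(II) Lewis acid binds the oxirane oxygen and ionises the tertiary, allylic C–O bond to a copper alkoxide/allyl cation (or η3-allylcopper) pair, which collapses by C–O bond formation at the unsubstituted CH2 terminus; this is a net 1,3-oxygen shift and a two-atom ring expansion driven by release of oxirane strain and formation of a tetrasubstituted alkene. The closest known reaction type is the copper-catalysed rearrangement of vinyl oxiranes to 2,5-dihydrofurans, which is established for aryl-substituted, trisubstituted oxiranes and 2-substituted vinyl groups. The five-membered ring closes in a formally 5-endo-trig (SN2′-type) mode, which is feasible because the allyl unit is ionised or copper-bound (reductive elimination from a six-membered oxacupracycle) and not a simple alkene. No new stereocentre is formed: the aryl-bearing carbon keeps the configuration from step 6 because its C–O bond is never broken, and the quaternary oxirane centre becomes sp2 after relaying the oxygen. The step needs ionisation at the quaternary carbon and closure at the CH2 terminus in preference to benzylic C–O cleavage or a 1,2-hydride shift to a ketone; the allylic tertiary centre, the only weakly donating 3,4,5-trimethoxyphenyl group, the non-participating silyl ether and the unhindered terminal methylene should secure this.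

Step 9
Reactants: 14 tert-butyl(dimethyl){[(2S)-2-(3,4,5-trimethoxyphenyl)-4-[(2,4,5-trimethoxyphenyl)methyl]-2,5-dihydrofuran-3-yl]methoxy}silane
Product: 15 [(2S)-2-(3,4,5-trimethoxyphenyl)-4-[(2,4,5-trimethoxyphenyl)methyl]-2,5-dihydrofuran-3-yl]methanol
Conditions: TBAF, THF, 0 °C
Reagents that add atoms: none
Why: Fluoride-mediated Si–O cleavage of a primary TBS ether is mild and should leave the allylic, benzylic C2–O bond and the C2 stereocentre untouched.

Step 10
Reactants: 15 [(2S)-2-(3,4,5-trimethoxyphenyl)-4-[(2,4,5-trimethoxyphenyl)methyl]-2,5-dihydrofuran-3-yl]methanol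
Product: 16 [(2R,3R,4R)-2-(3,4,5-trimethoxyphenyl)-4-[(2,4,5-trimethoxyphenyl)methyl]oxolan-3-yl]methanol
Conditions: H2 (1–5 bar), [Ir(cod)(PCy3)(py)]PF6 (5–10 mol%), CH2Cl2, rt
Reagents that add atoms: none
Why: Hydroxyl-assisted homogeneous hydrogenation with Crabtree's catalyst reduces tetrasubstituted allylic-alcohol alkenes without hydrogenolysis of benzylic ethers; syn addition of H2 to the face of the nearly flat dihydrofuran opposite the C2 aryl group should set C3 and C4 together and place CH2OH and the arylmethyl group cis to the aryl group (all-cis).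

**Compound list**

1 | 1-bromo-2,4,5-trimethoxybenzene | COc1cc(OC)c(OC)cc1Br | starting material
2 | 2,3-dibromoprop-1-ene | C=C(Br)CBr | starting material
3 | (2,4,5-trimethoxyphenyl)magnesium bromide | COc1cc(OC)c(OC)cc1[Mg]Br | intermediate
4 | 1-(2-bromoprop-2-en-1-yl)-2,4,5-trimethoxybenzene | COc1cc(OC)c(OC)cc1CC(Br)=C | intermediate
5 | 4,4,5,5-tetramethyl-2-[3-(2,4,5-trimethoxyphenyl)prop-1-en-2-yl]-1,3,2-dioxaborolane | COc1cc(OC)c(OC)cc1CC(=C)B1OC(C)(C)C(C)(C)O1 | intermediate
6 | ethyl (triphenylphosphoranylidene)acetate | CCOC(=O)C=P(c1ccccc1)(c1ccccc1)c1ccccc1 | starting material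
7 | 3,4,5-trimethoxybenzaldehyde | COc1cc(C=O)cc(OC)c1OC | starting material
8 | ethyl bromo(triphenylphosphoranylidene)acetate | CCOC(=O)C(Br)=P(c1ccccc1)(c1ccccc1)c1ccccc1 | intermediate
9 | ethyl (Z)-2-bromo-3-(3,4,5-trimethoxyphenyl)prop-2-enoate | CCOC(=O)/C(Br)=C/c1cc(OC)c(OC)c(OC)c1 | intermediate
10 | (Z)-2-bromo-3-(3,4,5-trimethoxyphenyl)prop-2-en-1-ol | OC/C(Br)=C/c1cc(OC)c(OC)c(OC)c1 | intermediate
11 | (E)-2-[3-(2,4,5-trimethoxyphenyl)prop-1-en-2-yl]-3-(3,4,5-trimethoxyphenyl)prop-2-en-1-ol | OC/C(C(=C)Cc1cc(OC)c(OC)cc1OC)=C/c1cc(OC)c(OC)c(OC)c1 | intermediate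
12 | [(2S,3S)-2-[3-(2,4,5-trimethoxyphenyl)prop-1-en-2-yl]-3-(3,4,5-trimethoxyphenyl)oxiran-2-yl]methanol | C=C(Cc1cc(OC)c(OC)cc1OC)[C@@]1(CO)O[C@H]1c1cc(OC)c(OC)c(OC)c1 | intermediate
13 | tert-butyl(dimethyl){[(2S,3S)-2-[3-(2,4,5-trimethoxyphenyl)prop-1-en-2-yl]-3-(3,4,5-trimethoxyphenyl)oxiran-2-yl]methoxy}silane | C=C(Cc1cc(OC)c(OC)cc1OC)[C@@]1(CO[Si](C)(C)C(C)(C)C)O[C@H]1c1cc(OC)c(OC)c(OC)c1 | intermediate
14 | tert-butyl(dimethyl){[(2S)-2-(3,4,5-trimethoxyphenyl)-4-[(2,4,5-trimethoxyphenyl)methyl]-2,5-dihydrofuran-3-yl]methoxy}silane | COc1cc(OC)c(OC)cc1CC1=C(CO[Si](C)(C)C(C)(C)C)[C@H](c2cc(OC)c(OC)c(OC)c2)OC1 | intermediate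
15 | [(2S)-2-(3,4,5-trimethoxyphenyl)-4-[(2,4,5-trimethoxyphenyl)methyl]-2,5-dihydrofuran-3-yl]methanol | COc1cc(OC)c(OC)cc1CC1=C(CO)[C@H](c2cc(OC)c(OC)c(OC)c2)OC1 | intermediate
16 | [(2R,3R,4R)-2-(3,4,5-trimethoxyphenyl)-4-[(2,4,5-trimethoxyphenyl)methyl]oxolan-3-yl]methanol | COc1cc(OC)c(OC)cc1C[C@H]1CO[C@@H](c2cc(OC)c(OC)c(OC)c2)[C@H]1CO | target

**Step count**

Total steps: 10. Longest linear sequence: 8 steps (steps 3–10 from 6 and 7; equally steps 1, 2, 5–10 from 1 and 2).

**Steps most likely to fail**

1. Step 8 (ring expansion). What may go wrong: after ionisation the intermediate may undergo a 1,2-hydride shift or proton loss instead of C–O closure at the CH2 terminus, or the benzylic C–O bond may ionise and erode the configuration at the aryl-bearing carbon. Fallback, setting out from 13 and rejoining at 14: the single catalytic isomerisation is replaced by a two-operation halide relay. Treatment of 13 with MgBr2·OEt2 (Et2O, −20 °C) should open the oxirane in the SN2′ sense at the CH2 terminus to the bromohydrin (1S,2Z)-3-(bromomethyl)-2-({[tert-butyl(dimethyl)silyl]oxy}methyl)-1-(3,4,5-trimethoxyphenyl)-4-(2,4,5-trimethoxyphenyl)but-2-en-1-ol F1. Its E isomer interconverts with it by bromide-mediated 1,3-transposition through the tertiary allylic bromide. NaH with catalytic Bu4NBr (THF, 0 °C) should then close the ring by intramolecular Williamson etherification (5-exo-tet, possible only for the Z isomer) to give 14 with the benzylic C–O bond untouched.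

2. Step 10 (hydrogenation). What may go wrong: the tetrasubstituted alkene may react sluggishly, so that double-bond migration toward C2 (loss of the stereocentre, enol ether formation) competes, or hydrogen may add in part from the aryl-bearing face. Fallback, setting out from 15 and rejoining at 16: concerted H2 addition is replaced by a polar conjugate reduction/protonation. Dess–Martin oxidation of 15 (NaHCO3, CH2Cl2) should give the enal (2S)-2-(3,4,5-trimethoxyphenyl)-4-[(2,4,5-trimethoxyphenyl)methyl]-2,5-dihydrofuran-3-carbaldehyde F2. Copper hydride conjugate reduction (Stryker's reagent, toluene) should deliver hydride to C4 anti to the C2 aryl group. Kinetic protonation of the enolate at −78 °C from the face opposite both the aryl and the new arylmethyl group should give the all-cis aldehyde (2R,3S,4R)-2-(3,4,5-trimethoxyphenyl)-4-[(2,4,5-trimethoxyphenyl)methyl]oxolane-3-carbaldehyde F3. This is reduced at once with NaBH4 (MeOH, −20 °C), before C3 can epimerise, to give 16.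

3. Step 6 (asymmetric epoxidation). What may go wrong: the bulky 2-alkenyl substituent may slow the titanium-templated oxygen transfer and lower the enantioselectivity, and the titanium Lewis acid may open the tertiary allylic, benzylic oxirane once formed. Fallback, setting out from 11 and rejoining at 13: the hydroxyl-directed epoxidation is replaced by a reagent-controlled dioxirane epoxidation of the protected alcohol. Silylation of 11 (TBSCl, imidazole, DMF) should give tert-butyl(dimethyl){[(2E)-2-[3-(2,4,5-trimethoxyphenyl)prop-1-en-2-yl]-3-(3,4,5-trimethoxyphenyl)prop-2-en-1-yl]oxy}silane F4. Shi epoxidation with the L-fructose-derived (enantiomeric) ketone catalyst (Oxone, K2CO3, MeCN/dimethoxymethane/buffer, 0 °C) should then epoxidise the trisubstituted styrenyl alkene in preference to the 1,1-disubstituted one, from the face that gives 13.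

**Further compounds**

F1 | step 8 | (1S,2Z)-3-(bromomethyl)-2-({[tert-butyl(dimethyl)silyl]oxy}methyl)-1-(3,4,5-trimethoxyphenyl)-4-(2,4,5-trimethoxyphenyl)but-2-en-1-ol | O[C@@H](c1cc(OC)c(OC)c(OC)c1)/C(CO[Si](C)(C)C(C)(C)C)=C(\CBr)Cc1cc(OC)c(OC)cc1OC
F2 | step 10 | (2S)-2-(3,4,5-trimethoxyphenyl)-4-[(2,4,5-trimethoxyphenyl)methyl]-2,5-dihydrofuran-3-carbaldehyde | COc1cc(OC)c(OC)cc1CC1=C(C=O)[C@H](c2cc(OC)c(OC)c(OC)c2)OC1
F3 | step 10 | (2R,3S,4R)-2-(3,4,5-trimethoxyphenyl)-4-[(2,4,5-trimethoxyphenyl)methyl]oxolane-3-carbaldehyde | COc1cc(OC)c(OC)cc1C[C@H]1CO[C@@H](c2cc(OC)c(OC)c(OC)c2)[C@H]1C=O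
F4 | step 6 | tert-butyl(dimethyl){[(2E)-2-[3-(2,4,5-trimethoxyphenyl)prop-1-en-2-yl]-3-(3,4,5-trimethoxyphenyl)prop-2-en-1-yl]oxy}silane | CC(C)(C)[Si](C)(C)OC/C(C(=C)Cc1cc(OC)c(OC)cc1OC)=C/c1cc(OC)c(OC)c(OC)c1
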